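**Retrosynthetic overview**

1. The target is reached from its 5,3'-bis-silyl ether by fluoride desilylation (last step).
2. Key disconnection C2–C3: the silylated dihydroflavonol comes from an isomeric, racemic seven-membered cyclic acetal (a 2-aryl-1,3-benzodioxepin-5-one) by a chiral-acid-catalysed, ring-contracting O-to-C (Petasis–Ferrier-type) rearrangement. An oxocarbenium ion at C2, still held on O1, and the enediol of the C3/C4 ketol close ring C and set C2 and C3 together.
3. Enabling feature: C2 is a benzylic carbon that carries the ring oxygen O1 and the 4-methoxyphenyl ring B, so it is a masked isovanillin carbonyl carbon that ionises easily. Its neighbour C3 is the oxygen-bearing α-carbon of the C4 aryl ketone, so C2 can be stored on the C3 oxygen as an O,O-acetal and then moved from oxygen to carbon.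
4. The acetal comes from the ring A ketol and isovanillin dimethyl acetal (transacetalisation), the ketol from the acetophenone by enolate hydroxylation. The ring A pattern (free O1–H para to prenyl, silylated 5-O ortho to prenyl) comes from symmetric 2',6'-dihydroxy-4'-methoxyacetophenone by O-prenylation, silylation and para-Claisen–Cope rearrangement.
5. Ring order: rings A and B are bought; the temporary seven-membered dioxepinone ring is formed first (step 7), ring C last (step 8).

Key step: step 8

Remark: flavonoid numbering (O1, C2, C3, C4, C4a, C5–C8, C8a, ring B primed) is used for all intermediates and TBS is tert-butyldimethylsilyl. The enantiomer of the acid of step 8 that leads to the (2R) series is chosen from the result of the first experiment.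

**Route**

Step 1
Reactants: 1 1-(2,6-dihydroxy-4-methoxyphenyl)ethan-1-one
Product: 2 1-[2-hydroxy-4-methoxy-6-(3-methylbut-2-en-1-yloxy)phenyl]ethan-1-one
Conditions: prenyl bromide (1.05 equiv), K2CO3 (1.2 equiv), acetone, reflux
Reagents that add atoms: prenyl bromide (1-bromo-3-methylbut-2-ene), CC(C)=CCBr
Why: Williamson ether synthesis on a symmetric diol, so only one mono-ether is possible, and the remaining OH is hydrogen-bonded to the ketone and should alkylate much more slowly; no stereocentre is formed.

Step 2
Reactants: 2 1-[2-hydroxy-4-methoxy-6-(3-methylbut-2-en-1-yloxy)phenyl]ethan-1-one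
Product: 3 1-[2-(tert-butyldimethylsilyloxy)-4-methoxy-6-(3-methylbut-2-en-1-yloxy)phenyl]ethan-1-one
Conditions: TBSCl, imidazole, DMF, 40 °C
Reagents that add atoms: tert-butyldimethylsilyl chloride, CC(C)(C)[Si](C)(C)Cl
Why: imidazole-mediated silylation of the chelated phenol marks this oxygen as the future 5-O before the rearrangement, so the two ring A oxygens stay distinguishable.

Step 3
Reactants: 3 1-[2-(tert-butyldimethylsilyloxy)-4-methoxy-6-(3-methylbut-2-en-1-yloxy)phenyl]ethan-1-one
Product: 6 1-[2-(tert-butyldimethylsilyloxy)-6-hydroxy-4-methoxy-3-(3-methylbut-2-en-1-yl)phenyl]ethan-1-one, via ortho-dienone 4 (not isolated), via para-dienone 5 (not isolated)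
Conditions: N,N-diethylaniline, 200 °C, sealed tube, argon
Reagents that add atoms: none
Why: tandem aromatic Claisen/Cope (para-Claisen) rearrangement, in which a [3,3] shift to the free ortho carbon gives 4 with a reversed prenyl group, a second [3,3] shift carries it to the para carbon (5) as a normal prenyl group, and enolisation gives the phenol with prenyl para to the freed O1–H and between OMe and OTBS.

Step 4
Reactants: 6 1-[2-(tert-butyldimethylsilyloxy)-6-hydroxy-4-methoxy-3-(3-methylbut-2-en-1-yl)phenyl]ethan-1-one
Product: 8 1-[2-(tert-butyldimethylsilyloxy)-6-hydroxy-4-methoxy-3-(3-methylbut-2-en-1-yl)phenyl]-2-hydroxyethan-1-one, via dilithium phenoxide enolate 7 (not isolated)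
Conditions: LiN(SiMe3)2 (2.3 equiv), THF, −78 °C; 3-phenyl-2-(phenylsulfonyl)oxaziridine (1.3 equiv), −78 °C; AcOH quench at −78 °C
Reagents that add atoms: 3-phenyl-2-(phenylsulfonyl)oxaziridine, O=S(=O)(N1OC1c1ccccc1)c1ccccc1
Why: enolate hydroxylation with an N-sulfonyloxaziridine, where the methyl-ketone enolate of the dianion attacks the oxaziridine oxygen, the prenyl alkene is inert to this oxidant at low temperature and the cold acidic quench is meant to forestall silyl transfer; no stereocentre is formed.

Step 5
Reactants: 9 3-hydroxy-4-methoxybenzaldehyde (isovanillin)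
Product: 10 3-(tert-butyldimethylsilyloxy)-4-methoxybenzaldehyde
Conditions: TBSCl, imidazole, CH2Cl2, rt
Reagents that add atoms: tert-butyldimethylsilyl chloride, CC(C)(C)[Si](C)(C)Cl
Why: standard silylation of a free phenol, which keeps the 3'-oxygen out of the acetal chemistry and is removed together with the 5-O-silyl group at the end.

Step 6
Reactants: 10 3-(tert-butyldimethylsilyloxy)-4-methoxybenzaldehyde
Product: 11 tert-butyl[5-(dimethoxymethyl)-2-methoxyphenoxy]dimethylsilane
Conditions: HC(OMe)3, PPTS (2 mol %), MeOH, rt; Et3N quench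
Reagents that add atoms: trimethyl orthoformate, COC(OC)OC; methanol (solvent, exchanges with the orthoformate), CO
Why: acid-catalysed acetalisation with the orthoformate as water scavenger gives the activated aldehyde equivalent needed for mild acetal exchange, and aryl silyl ethers tolerate this weak acid.

Step 7
Reactants: 8 1-[2-(tert-butyldimethylsilyloxy)-6-hydroxy-4-methoxy-3-(3-methylbut-2-en-1-yl)phenyl]-2-hydroxyethan-1-one; 11 tert-butyl[5-(dimethoxymethyl)-2-methoxyphenoxy]dimethylsilane
Product: 13 rac-6-(tert-butyldimethylsilyloxy)-2-[3-(tert-butyldimethylsilyloxy)-4-methoxyphenyl]-8-methoxy-7-(3-methylbut-2-en-1-yl)-4H-1,3-benzodioxepin-5-one, via acyclic mixed acetal 12 (not isolated)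
Conditions: PPTS (10 mol %), toluene, 5 Å MS, 50 °C, methanol removed under reduced pressure; Et3N quench, Et3N-deactivated silica
Reagents that add atoms: none
Why: acid-catalysed transacetalisation in which the primary ketol hydroxyl exchanges first (12) and the chelated phenol O1–H then closes the seven-membered ring as methanol is removed, the weak acid being chosen so that the aryl-oxocarbenium ion of step 8 is not yet reached; the acetal stereocentre is formed racemic and is erased in step 8.

Step 8
Reactants: 13 rac-6-(tert-butyldimethylsilyloxy)-2-[3-(tert-butyldimethylsilyloxy)-4-methoxyphenyl]-8-methoxy-7-(3-methylbut-2-en-1-yl)-4H-1,3-benzodioxepin-5-one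
Product: 15 (2R,3R)-5-(tert-butyldimethylsilyloxy)-2-[3-(tert-butyldimethylsilyloxy)-4-methoxyphenyl]-3-hydroxy-7-methoxy-6-(3-methylbut-2-en-1-yl)-2,3-dihydro-4H-chromen-4-one, via oxocarbenium enediol cation 14 (not isolated)
Conditions: 3,3'-bis(2,4,6-triisopropylphenyl)-1,1'-binaphthyl-2,2'-diyl N-triflylphosphoramide (5 mol %; the antipode that gives (2R,3R)-15), toluene (0.02 M), 5 Å MS, 0 °C to rt
Reagents that add atoms: none
Why: Proposed new method: the chiral acid protonates the acetal at the oxygen that sits on C3, the bond from C2 to that oxygen ionises to an oxocarbenium ion at C2 that stays bound to ring A through O1 and is stabilised by the 4-methoxyphenyl ring B, the released ketol enolises to the enediol (ion pair 14), and C3 of the enediol adds to C2, after which proton loss gives the C4 ketone and returns the acid, so that C2 moves from oxygen to carbon and the seven-membered acetal ring contracts to ring C. The closest known reaction types are the Petasis–Ferrier rearrangement of cyclic enol acetals to pyran-4-ones, its chiral-phosphoric-acid-catalysed variant that contracts seven-membered cyclic vinyl acetals, and chiral-Brønsted-acid-controlled Mukaiyama- and Prins-type additions to oxocarbenium ions; what has not been shown is an aryl-oxygen-bound oxocarbenium ion paired with an enediol released from an α-ketol acetal. Ring C closes by a 6-endo-trig addition to the O1=C2 oxocarbenium bond in which the enol double bond C3=C4 also lies inside the new ring (6-enolendo), the bond formed being C2–C3. C2 is controlled by the catalyst, whose anion should hold both enediol hydroxyls by hydrogen bonds and shield one face of the planar oxocarbenium ion, and because the acetal stereocentre is erased on ionisation both enantiomers of 13 should converge on one product; C3 is controlled by C2 through a half-chair transition state with aryl and hydroxyl trans-diequatorial, and any 2,3-cis material can equilibrate at C3 through the enol to the more stable trans isomer under the same acid. The step needs bond formation at C3 and not at C4 of the enediol and needs intramolecular capture of the cation: the electron-rich ring A on C4 stabilises the charge that develops at C4 when C3 attacks and the product is a conjugated aryl ketone in a six- instead of a five-membered ring, the alternative C2–O1 ionisation only re-forms the acetal, the 5-O-silyl group keeps that oxygen away from the prenyl group under acid, and high dilution over molecular sieves should suppress intermolecular arylation and hydrolysis.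

Step 9
Reactants: 15 (2R,3R)-5-(tert-butyldimethylsilyloxy)-2-[3-(tert-butyldimethylsilyloxy)-4-methoxyphenyl]-3-hydroxy-7-methoxy-6-(3-methylbut-2-en-1-yl)-2,3-dihydro-4H-chromen-4-one
Product: 16 (2R,3R)-3,5-dihydroxy-2-(3-hydroxy-4-methoxyphenyl)-7-methoxy-6-(3-methylbut-2-en-1-yl)-2,3-dihydro-4H-chromen-4-one
Conditions: Bu4NF (2.2 equiv), AcOH (2.5 equiv), THF, 0 °C
Reagents that add atoms: none
Why: fluoride-mediated cleavage of both aryl silyl ethers, with acetic acid buffering so that the base-labile 3-hydroxychromanone (C3 epimerisation, ring opening at O1–C2) and both stereocentres should remain untouched.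

**Compound list**

1 | 1-(2,6-dihydroxy-4-methoxyphenyl)ethan-1-one | CC(=O)c1c(O)cc(OC)cc1O | starting material
2 | 1-[2-hydroxy-4-methoxy-6-(3-methylbut-2-en-1-yloxy)phenyl]ethan-1-one | CC(=O)c1c(O)cc(OC)cc1OCC=C(C)C | intermediate
3 | 1-[2-(tert-butyldimethylsilyloxy)-4-methoxy-6-(3-methylbut-2-en-1-yloxy)phenyl]ethan-1-one | CC(=O)c1c(O[Si](C)(C)C(C)(C)C)cc(OC)cc1OCC=C(C)C | intermediate
4 | 2-acetyl-3-(tert-butyldimethylsilyloxy)-5-methoxy-6-(2-methylbut-3-en-2-yl)cyclohexa-2,4-dien-1-one (racemic, not isolated) | CC(=O)C1=C(O[Si](C)(C)C(C)(C)C)C=C(OC)C(C(C)(C)C=C)C1=O | intermediate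
5 | 2-acetyl-3-(tert-butyldimethylsilyloxy)-5-methoxy-4-(3-methylbut-2-en-1-yl)cyclohexa-2,5-dien-1-one (racemic, not isolated) | CC(=O)C1=C(O[Si](C)(C)C(C)(C)C)C(CC=C(C)C)C(OC)=CC1=O | intermediate
6 | 1-[2-(tert-butyldimethylsilyloxy)-6-hydroxy-4-methoxy-3-(3-methylbut-2-en-1-yl)phenyl]ethan-1-one | CC(=O)c1c(O[Si](C)(C)C(C)(C)C)c(CC=C(C)C)c(OC)cc1O | intermediate
7 | dilithium phenoxide enolate of 6 (not isolated) | [Li+].[Li+].C=C([O-])c1c(O[Si](C)(C)C(C)(C)C)c(CC=C(C)C)c(OC)cc1[O-] | intermediate
8 | 1-[2-(tert-butyldimethylsilyloxy)-6-hydroxy-4-methoxy-3-(3-methylbut-2-en-1-yl)phenyl]-2-hydroxyethan-1-one | OCC(=O)c1c(O[Si](C)(C)C(C)(C)C)c(CC=C(C)C)c(OC)cc1O | intermediate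
9 | 3-hydroxy-4-methoxybenzaldehyde (isovanillin) | COc1ccc(C=O)cc1O | starting material
10 | 3-(tert-butyldimethylsilyloxy)-4-methoxybenzaldehyde | COc1ccc(C=O)cc1O[Si](C)(C)C(C)(C)C | intermediate
11 | tert-butyl[5-(dimethoxymethyl)-2-methoxyphenoxy]dimethylsilane | COc1ccc(C(OC)OC)cc1O[Si](C)(C)C(C)(C)C | intermediate
12 | 1-[2-(tert-butyldimethylsilyloxy)-6-hydroxy-4-methoxy-3-(3-methylbut-2-en-1-yl)phenyl]-2-{[3-(tert-butyldimethylsilyloxy)-4-methoxyphenyl](methoxy)methoxy}ethan-1-one (racemic, not isolated) | COc1ccc(C(OC)OCC(=O)c2c(O)cc(OC)c(CC=C(C)C)c2O[Si](C)(C)C(C)(C)C)cc1O[Si](C)(C)C(C)(C)C | intermediate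
13 | rac-6-(tert-butyldimethylsilyloxy)-2-[3-(tert-butyldimethylsilyloxy)-4-methoxyphenyl]-8-methoxy-7-(3-methylbut-2-en-1-yl)-4H-1,3-benzodioxepin-5-one | COc1ccc(C2OCC(=O)c3c(O2)cc(OC)c(CC=C(C)C)c3O[Si](C)(C)C(C)(C)C)cc1O[Si](C)(C)C(C)(C)C | intermediate
14 | ring-opened cation: {[3-(tert-butyldimethylsilyloxy)-4-methoxyphenyl]methylidene}[3-(tert-butyldimethylsilyloxy)-2-(1,2-dihydroxyethenyl)-5-methoxy-4-(3-methylbut-2-en-1-yl)phenyl]oxonium, counter-ion the conjugate base of the acid catalyst (not isolated) | COc1ccc(C=[O+]c2cc(OC)c(CC=C(C)C)c(O[Si](C)(C)C(C)(C)C)c2C(O)=CO)cc1O[Si](C)(C)C(C)(C)C | intermediate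
15 | (2R,3R)-5-(tert-butyldimethylsilyloxy)-2-[3-(tert-butyldimethylsilyloxy)-4-methoxyphenyl]-3-hydroxy-7-methoxy-6-(3-methylbut-2-en-1-yl)-2,3-dihydro-4H-chromen-4-one | COc1ccc([C@H]2Oc3cc(OC)c(CC=C(C)C)c(O[Si](C)(C)C(C)(C)C)c3C(=O)[C@@H]2O)cc1O[Si](C)(C)C(C)(C)C | intermediate
16 | (2R,3R)-3,5-dihydroxy-2-(3-hydroxy-4-methoxyphenyl)-7-methoxy-6-(3-methylbut-2-en-1-yl)-2,3-dihydro-4H-chromen-4-one | COc1ccc([C@H]2Oc3cc(OC)c(CC=C(C)C)c(O)c3C(=O)[C@@H]2O)cc1O | target

**Step count and risks**

Total step count: 9. Longest linear sequence: 7 steps (steps 1, 2, 3, 4, 7, 8, 9 from compound 1).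

Steps most likely to fail:

1. Step 8 (proposed new method). The ion pair may collapse with poor facial selectivity at C2, the oxocarbenium ion may be lost to intermolecular arylation of the electron-rich rings, or ionisation may run only along the unproductive C2–O1 channel so that the acetal is returned or hydrolysed. Fallback with known chemistry, setting out from 8 and 10 and returning at 15: a direct catalytic asymmetric aldol addition of ketol 8 to aldehyde 10 with the dinuclear zinc catalyst made from Et2Zn and ProPhenol, 2,6-bis{[2-(hydroxydiphenylmethyl)pyrrolidin-1-yl]methyl}-4-methylphenol (THF, 4 Å MS, −30 °C, one further equivalent of Et2Zn to cap the phenol, ligand antipode chosen for this diol) should give the syn-diol (2R,3S)-1-[2-(tert-butyldimethylsilyloxy)-6-hydroxy-4-methoxy-3-(3-methylbut-2-en-1-yl)phenyl]-3-[3-(tert-butyldimethylsilyloxy)-4-methoxyphenyl]-2,3-dihydroxypropan-1-one F1. An intramolecular Mitsunobu etherification (PPh3, diisopropyl azodicarboxylate, THF, 0 °C) then closes ring C at O1–C2 with inversion at the benzylic carbon and gives 15.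

2. Step 7. Ring closure to the seven-membered mixed aryl alkyl acetal may stall at open-chain or oligomeric acetals, or acid-promoted aldol-type coupling between the enolising ketol and the acetal-derived oxocarbenium ion may overtake acetal exchange. Fallback by oxidative acetalisation, setting out from 8 and 10 and returning at 13: reduction of 10 (NaBH4, MeOH) gives [3-(tert-butyldimethylsilyloxy)-4-methoxyphenyl]methanol F2, and PBr3 (Et2O, 0 °C) gives [5-(bromomethyl)-2-methoxyphenoxy](tert-butyl)dimethylsilane F3. Williamson alkylation of the phenol of 8 with F3 (K2CO3, acetone, rt, argon) gives 1-[2-(tert-butyldimethylsilyloxy)-6-{[3-(tert-butyldimethylsilyloxy)-4-methoxyphenyl]methoxy}-4-methoxy-3-(3-methylbut-2-en-1-yl)phenyl]-2-hydroxyethan-1-one F4. DDQ (1.2 equiv, 4 Å MS, CH2Cl2, 0 °C) then abstracts hydride from the electron-rich benzylic ether carbon, and the ketol hydroxyl traps the cation to give 13.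

3. Step 4. Silyl transfer from the neighbouring aryl oxygen to the enolate or to the new alkoxide, addition of the enolate to the sulfonimine by-product, or over-oxidation of the primary ketol may erode the step. Fallback by neutral silyl enol ether oxidation, setting out from 6 and returning at 8: soft enolisation and silylation (TMSOTf, Et3N, CH2Cl2, 0 °C) gives tert-butyl{6-methoxy-2-(3-methylbut-2-en-1-yl)-3-(trimethylsilyloxy)... } in full {[3-methoxy-2-(3-methylbut-2-en-1-yl)-5-(trimethylsilyloxy)-6-[1-(trimethylsilyloxy)ethenyl]phenoxy]}(tert-butyl)dimethylsilane F5. Rubottom-type oxidation of the silyl enol ether with 3-phenyl-2-(phenylsulfonyl)oxaziridine (CHCl3, rt to 50 °C, no base) gives 1-[2-(tert-butyldimethylsilyloxy)-4-methoxy-3-(3-methylbut-2-en-1-yl)-6-(trimethylsilyloxy)phenyl]-2-(trimethylsilyloxy)ethan-1-one F6. Mild acidic cleavage of the two trimethylsilyl groups (aqueous citric acid, MeOH, rt), which spares the aryl TBS ether, gives 8.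

**Further compounds**

F1 | step 8 | (2R,3S)-1-[2-(tert-butyldimethylsilyloxy)-6-hydroxy-4-methoxy-3-(3-methylbut-2-en-1-yl)phenyl]-3-[3-(tert-butyldimethylsilyloxy)-4-methoxyphenyl]-2,3-dihydroxypropan-1-one | COc1ccc([C@H](O)[C@@H](O)C(=O)c2c(O)cc(OC)c(CC=C(C)C)c2O[Si](C)(C)C(C)(C)C)cc1O[Si](C)(C)C(C)(C)C
F2 | step 7 | [3-(tert-butyldimethylsilyloxy)-4-methoxyphenyl]methanol | COc1ccc(CO)cc1O[Si](C)(C)C(C)(C)C
F3 | step 7 | [5-(bromomethyl)-2-methoxyphenoxy](tert-butyl)dimethylsilane | COc1ccc(CBr)cc1O[Si](C)(C)C(C)(C)C
F4 | step 7 | 1-[2-(tert-butyldimethylsilyloxy)-6-{[3-(tert-butyldimethylsilyloxy)-4-methoxyphenyl]methoxy}-4-methoxy-3-(3-methylbut-2-en-1-yl)phenyl]-2-hydroxyethan-1-one | OCC(=O)c1c(O[Si](C)(C)C(C)(C)C)c(CC=C(C)C)c(OC)cc1OCc1ccc(OC)c(O[Si](C)(C)C(C)(C)C)c1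
F5 | step 4 | [3-methoxy-2-(3-methylbut-2-en-1-yl)-5-(trimethylsilyloxy)-6-[1-(trimethylsilyloxy)ethenyl]phenoxy](tert-butyl)dimethylsilane | C=C(O[Si](C)(C)C)c1c(O[Si](C)(C)C(C)(C)C)c(CC=C(C)C)c(OC)cc1O[Si](C)(C)C
F6 | step 4 | 1-[2-(tert-butyldimethylsilyloxy)-4-methoxy-3-(3-methylbut-2-en-1-yl)-6-(trimethylsilyloxy)phenyl]-2-(trimethylsilyloxy)ethan-1-one | C[Si](C)(C)OCC(=O)c1c(O[Si](C)(C)C(C)(C)C)c(CC=C(C)C)c(OC)cc1O[Si](C)(C)C
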